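## Structural features

The target is a 2,3-trans dihydroflavonol. Ring A is a phloroglucinol-type benzene with free hydroxyls at C5 and C7 and a prenyl (3-methylbut-2-en-1-yl) group at C8; it is fused through C4a and C8a to ring C, a dihydropyran-4-one made of O1, C2, C3 and the C4 ketone, and ring B, a 4-hydroxy-3-methoxyphenyl group, is attached at C2. The only stereocentres, C2 (aryl, O1) and C3 (hydroxyl), are neighbours, both R, and trans, which is the diequatorial and thermodynamically favoured arrangement. Three parts are fragile: the prenyl alkene (strong acid would cyclise it onto the C7 hydroxyl; electrophilic oxidants and hydrogenation would consume it), the β-aryloxy ketone O1–C2–C3–C4 (base can expel O1 and open ring C to a chalcone, which erases C2, and a free 4′-hydroxyl assists the same ionisation), and the α-ketol at C3/C4 (epimerisation, dehydrogenation to the flavonol). The real difficulty is twofold: fixing the absolute configuration at C2 in a ring that can racemise by ring–chain opening, and placing the prenyl group at C8 and not C6, which means telling apart the two carbonyl-flanking oxygens of an acylphloroglucinol (the future O1 and O5). The key step exploits C2: it is benzylic to ring B and bears O1, so in a precursor opened at C2–C3 it is the CH2 of an aryl benzyl ether whose C–H bonds are doubly activated and lie six atoms from a carbene carbon generated at C3 beside the C4 ketone. In the C3-unsubstituted chromanone the same spatial arrangement at C2 carries the descriptor S, because C1′ outranks a CH2 at C3 but not a CH(OH); the structures were checked on this point and needed no correction.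

## Logic of the disconnections

**15 ⇒ 14.** The three phenolic O–Si bonds (O5, O7, O4′) are cut. Free phenols would quench a carbene and make ring C labile to base, so they stay masked until the end. The skeleton is unchanged; the gain is an endgame that uses only buffered fluoride and therefore spares the prenyl alkene and both stereocentres. The forward step must be close to neutral.

**14 ⇒ 12 (through 13).** The C3–O bond is cut. C3 is α to the C4 ketone, so its oxygen can come from an electrophilic oxygen donor acting on enolate 13. This leaves a ketone with a single stereocentre. The forward step must add oxygen anti to the C2 aryl group, must not let 13 expel O1, and must use an oxidant that ignores the prenyl alkene.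

**12 ⇒ 11.** The C2–C3 bond is cut, which opens ring C and removes the last stereocentre. What remains is an achiral aryl benzyl ether with a diazomethyl ketone, so the stereocentre and the ring are formed in one catalytic step. The forward step must insert a C3 carbene into one enantiotopic C2–H bond in preference to attack on O1, O5 or the alkene. Three design choices in 11 serve this:
- O5 and O7 carry triisopropylsilyl groups in place of tert-butyldimethylsilyl. They have no C–H α to oxygen, they shield the O5 lone pairs beside the carbene, and they resist transfer to an adjacent enolate oxygen in the two base steps.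
- O4′ keeps a tert-butyldimethylsilyl group, which is remote and electron-releasing toward C2.
- The prenyl group is meta to the carbene-bearing carbon and cannot be reached intramolecularly.

**11 ⇒ 8 (through 10 and 9).** The C3=N2 bond is cut. The diazo group is put on last, onto a stable methyl ketone, by acylative activation and diazo transfer, so neither diazomethane nor an acid chloride is needed. The forward step needs a kinetic enolate at low temperature and silyl groups that tolerate it.

**8 ⇒ 4 + 7.** The O1–CH2 bond is cut. This is the convergent cut that separates the ring A piece from the ring B piece. The forward step must etherify a hindered, chelated phenol without base strong enough to move aryl silyl groups; using alcohol 7 directly under redox-condensation conditions also avoids an ionisation-prone benzylic halide.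

**4 ⇒ 3.** The O5–Si and O7–Si bonds are cut. The forward step must silylate two of three hydroxyls and leave free the one wedged between acetyl and prenyl; a bulky silyl group is chosen to make that steric distinction as large as possible.

**3 ⇒ 1 + 2.** The ring A–prenyl C–C bond is cut. Because 1 is symmetric, the two nuclear positions are equivalent and mono-C-alkylation can give only one isomer. The forward step must favour C- over O-alkylation and stop at one prenyl group.

**7 ⇒ 6 ⇒ 5.** A C–H bond (aldehyde reduction) and the O4′–Si bond are cut, leading to a cheap aromatic aldehyde that already has the ring B oxygenation pattern. Both forward steps are routine.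

## Other disconnections considered

**Alternative 1:** Ring A is made last by cutting C4a–C5 and C8–C8a. The pieces are the enantiopure bromo dihydropyranone A2 (ring C with C2 and C3 already trans and bromine on C4a) and the prenyl-bearing 1-methoxy-1,3-bis(silyloxy)diene A3. In the forward step the diene terminus carrying the prenyl group would bond to C8a and the ketene acetal carbon to C4a; loss of HBr, methanol and the silyl groups would aromatise the new ring to give A1.
- In its favour: the C8 position of the prenyl group follows from the polarity of A3 and not from a selective protection, which is better than the chosen plan, where step 2 carries that burden. The ring A hydroxyls appear unprotected, and two skeletal bonds form at once. The stereocentres are not created in the key step, so on stereochemical certainty of the key step it is at least the equal of step 7.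
- Against it: the C4a=C8a bond belongs to a vinylogous ester and is a reluctant acceptor. Once the diene has added at C8a, O1 becomes a β-leaving group of the C4 enolate, so opening of ring C would compete with loss of bromide. The C3 silyloxy ketone next to the reacting enone could epimerise. A2 must be made enantiopure with its aryl group and then brominated, which is expected to take more steps than the whole way to 11. A1 still needs a methoxymethyl group removed with acid beside a prenyl group and a free C7 hydroxyl.
- Comparison: both plans have a competing path through O1 (β-elimination there, ylide formation here). On structure the alternative is better for ring A regiochemistry; on step economy and on the mildness of the endgame the chosen plan is better.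

**Alternative 2:** The C3–C4 bond is cut. The precursor is dialdehyde A5, in which the ring A aldehyde is tethered through O1 to an α-aryloxy arylacetaldehyde. A chiral triazolylidene carbene would turn the ring A aldehyde into an acyl anion equivalent that adds to the tethered aldehyde. C3–C4 forms and ring C closes; because the future C2 of A5 epimerises readily, one epimer could be funnelled into A4.
- In its favour: C3 arrives with its hydroxyl, so no separate oxidation and no enolate of a flavanone is needed, which is better than the chosen plan. Both stereocentres come from one catalytic step. No diazo compound and no metal are involved, so on handling it is the equal or the better.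
- Against it: the ring A aldehyde is flanked by two oxygens and is the slower carbonyl to engage the carbene, whereas the aliphatic aldehyde is the faster. An α-aryloxy aldehyde that has added the carbene can expel its aryloxide, here the whole ring A phenoxide, which would sever the tether. The α-ketol product could epimerise or revert in the basic medium. The methoxymethyl ethers must finally be removed with acid in the presence of the prenyl group and a free C7 hydroxyl.
- Comparison: the route to A5 is judged about as long as that to 11, and one step is saved after ring closure, so step economy is roughly equal. The chosen plan has the more predictable chemoselectivity and the milder deprotection.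

**Alternative 3:** Two bonds are cut, C3–C4 and O1–C2, giving the salicylaldehyde dimethyl acetal A7 and the (E)-alkenylboronate A8. Acid would ionise A7 to a 4-methoxy ortho-quinone methide; the boron-bearing alkene carbon would attack C4 and O1 would close onto the benzylic cation at C2, giving A6 with C2 and C3 trans.
- In its favour: it is the most convergent of the four plans. Two ring bonds and both stereocentres form in one step, and boron at C3 is a masked hydroxyl that oxidises with retention, which is better than the chosen plan in bonds and stereocentres per step. It uses the same silyl protection and fluoride endgame, so it is equal there.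
- Against it: absolute configuration would have to come from a chiral acid or counter-anion acting on a cationic, probably stepwise addition to a weakly nucleophilic alkene, which is the least secured element of any of the plans. The ionising acid threatens the prenyl group and the aryl silyl ethers. C4 arrives as a methyl ether and must be taken to the ketone by ether cleavage and benzylic oxidation next to the C3 hydroxyl, with elimination toward a flav-3-ene as a side path.
- Comparison: three or four operations would follow A6, where two follow 12. The alternative wins on convergence; the chosen plan wins on redox economy after the key step and on the precedent for its enantiocontrol.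

Key step: step 7

Assumption: Rh2(PTTL)4, dirhodium tetrakis[N-phthaloyl-tert-leucinate], is used as the enantiomer that favours the insertion leading to (2S)-12.

## Route

Step 1
Reactants: 1 2,4,6-trihydroxyacetophenone; 2 prenyl bromide (1-bromo-3-methylbut-2-ene)
Product: 3 1-[2,4,6-trihydroxy-3-(3-methylbut-2-en-1-yl)phenyl]ethanone
Conditions: DBU (1 equiv), THF, 0 °C → rt; 2 added slowly to a slight excess of 1
Reagents that add atoms: none
Why: Nuclear C-prenylation of an acylphloroglucinol: the ambident phenoxide is alkylated at its electron-rich ring carbon by the allylic bromide. The two free ring positions of 1 are equivalent, so only one mono-C-prenyl isomer can form; slow addition and excess 1 limit bis-alkylation and O-alkylation.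

Step 2
Reactants: 3 1-[2,4,6-trihydroxy-3-(3-methylbut-2-en-1-yl)phenyl]ethanone
Product: 4 1-[2-hydroxy-3-(3-methylbut-2-en-1-yl)-4,6-bis(triisopropylsilyloxy)phenyl]ethanone
Conditions: iPr3SiCl (2.1 equiv), imidazole, DMF, 0 °C → rt
Reagents that add atoms: triisopropylsilyl chloride, CC(C)[Si](Cl)(C(C)C)C(C)C
Why: Imidazole-promoted silylation of phenols. The unchelated hydroxyl para to the acetyl group should react first; of the two carbonyl-flanking hydroxyls, the one with a single ortho neighbour should take the second bulky silyl group, leaving the hydroxyl wedged between acetyl and prenyl as the chelated phenol.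

Step 3
Reactants: 5 vanillin (4-hydroxy-3-methoxybenzaldehyde)
Product: 6 4-(tert-butyldimethylsilyloxy)-3-methoxybenzaldehyde
Conditions: tBuMe2SiCl, imidazole, CH2Cl2, rt
Reagents that add atoms: tert-butyldimethylsilyl chloride, CC(C)(C)[Si](C)(C)Cl
Why: Standard silylation of an unhindered, acidic phenol.

Step 4
Reactants: 6 4-(tert-butyldimethylsilyloxy)-3-methoxybenzaldehyde
Product: 7 [4-(tert-butyldimethylsilyloxy)-3-methoxyphenyl]methanol
Conditions: NaBH4, MeOH/THF, 0 °C
Reagents that add atoms: none
Why: Borohydride reduction of an aromatic aldehyde; the aryl silyl ether tolerates brief exposure at 0 °C.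

Step 5
Reactants: 4 1-[2-hydroxy-3-(3-methylbut-2-en-1-yl)-4,6-bis(triisopropylsilyloxy)phenyl]ethanone; 7 [4-(tert-butyldimethylsilyloxy)-3-methoxyphenyl]methanol
Product: 8 1-[2-{[4-(tert-butyldimethylsilyloxy)-3-methoxybenzyl]oxy}-3-(3-methylbut-2-en-1-yl)-4,6-bis(triisopropylsilyloxy)phenyl]ethanone
Conditions: PPh3, iPrO2CN=NCO2iPr (DIAD), THF, 0 °C → rt
Reagents that add atoms: none
Why: Mitsunobu etherification: the primary benzylic alcohol is activated as its oxyphosphonium salt and displaced by the ortho-acyl phenol, which is acidic enough for the reaction. The neutral conditions avoid carbonate bases that could move or remove aryl silyl groups and avoid a para-silyloxybenzyl halide.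

Step 6
Reactants: 8 1-[2-{[4-(tert-butyldimethylsilyloxy)-3-methoxybenzyl]oxy}-3-(3-methylbut-2-en-1-yl)-4,6-bis(triisopropylsilyloxy)phenyl]ethanone
Product: 11 2-diazo-1-[2-{[4-(tert-butyldimethylsilyloxy)-3-methoxybenzyl]oxy}-3-(3-methylbut-2-en-1-yl)-4,6-bis(triisopropylsilyloxy)phenyl]ethanone, via lithium enolate 9 (not isolated), via trifluoroacetyl ketone 10 (not isolated)
Conditions: LiN(SiMe3)2, THF, −78 °C; CF3CO2CH2CF3, −78 °C; aq. NH4Cl work-up, crude 10 taken on; 4-AcNHC6H4SO2N3, Et3N, H2O (1 equiv), MeCN, rt
Reagents that add atoms: 2,2,2-trifluoroethyl trifluoroacetate, FC(F)(F)COC(=O)C(F)(F)F (its CF3CO group is carried only by 10); 4-acetamidobenzenesulfonyl azide, CC(=O)Nc1ccc(cc1)S(=O)(=O)N=[N+]=[N-] (the two diazo nitrogens of 11)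
Why: Detrifluoroacetylative Regitz-type diazo transfer: the kinetic enolate 9 is C-acylated to the activated 1,3-diketone 10, which takes the diazo group from the sulfonyl azide and loses trifluoroacetyl as the N-acylsulfonamide. Strong base is used only at −78 °C, where the ortho triisopropylsilyl ether is not expected to migrate to the enolate oxygen.

Step 7
Reactants: 11 2-diazo-1-[2-{[4-(tert-butyldimethylsilyloxy)-3-methoxybenzyl]oxy}-3-(3-methylbut-2-en-1-yl)-4,6-bis(triisopropylsilyloxy)phenyl]ethanone
Product: 12 (2S)-2-[4-(tert-butyldimethylsilyloxy)-3-methoxyphenyl]-8-(3-methylbut-2-en-1-yl)-5,7-bis(triisopropylsilyloxy)-2,3-dihydro-4H-chromen-4-one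
Conditions: Rh2(PTTL)4 (2 mol %) of the hand that gives (2S)-12, CH2Cl2, 4 Å MS, 0 °C, 11 added over 2 h at high dilution
Reagents that add atoms: none
Why: Rh2(PTTL)4 decomposes 11 with loss of N2 to an electrophilic rhodium carbene at C3, which inserts into one of the two enantiotopic C–H bonds of the O1–CH2–aryl group through a three-centre, hydride-transfer-like transition state held in a six-atom array (C3, C4, C4a, C8a, O1, C2); C2–C3 forms and the hydrogen ends on C3. The closest known reaction type is the dirhodium tetracarboxylate-catalysed intramolecular C–H insertion of ortho-alkoxyaryl diazoketones next to the ether oxygen, which gives chroman-4-ones and has been run with chiral dirhodium carboxylates. Ring C closes by C–C bond formation in a 1,6-insertion; a five-membered alternative does not exist because the 1,5-position is O1, which carries no hydrogen. The single new stereocentre C2 is controlled by the catalyst: the chiral pocket of the four N-phthaloyl-tert-leucinate ligands distinguishes the two benzylic hydrogens and so the face of C2 that bonds to C3, the (2S) product being sought. The step needs insertion to outrun oxonium ylide formation at O1 followed by 1,2-benzyl migration; the substrate helps because the C2–H bonds are activated by both O1 and the para-silyloxy donor of ring B, while the O1 lone pairs are drained by the ortho acyl group and crowded by the C8 prenyl group. It also needs the carbene to ignore O5 and the alkene: O5 carries a triisopropylsilyl group with no α C–H bond and a shielded lone pair, and the prenyl group is meta to the carbene-bearing carbon, so no unstrained transition state for cyclopropanation or allylic insertion exists. Slow addition at high dilution suppresses carbene dimerisation and intermolecular attack on the alkene.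

Step 8
Reactants: 12 (2S)-2-[4-(tert-butyldimethylsilyloxy)-3-methoxyphenyl]-8-(3-methylbut-2-en-1-yl)-5,7-bis(triisopropylsilyloxy)-2,3-dihydro-4H-chromen-4-one
Product: 14 (2R,3R)-2-[4-(tert-butyldimethylsilyloxy)-3-methoxyphenyl]-3-hydroxy-8-(3-methylbut-2-en-1-yl)-5,7-bis(triisopropylsilyloxy)-2,3-dihydro-4H-chromen-4-one, via sodium enolate 13 (not isolated)
Conditions: NaN(SiMe3)2 (1.1 equiv), THF, −78 °C, 20 min; (±)-trans-2-(phenylsulfonyl)-3-phenyloxaziridine, −78 °C; AcOH quench at −78 °C
Reagents that add atoms: 2-(phenylsulfonyl)-3-phenyloxaziridine, O=S(=O)(c1ccccc1)N1OC1c1ccccc1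
Why: Davis oxidation of a ketone enolate: 13 attacks the oxaziridine oxygen on the face of C3 anti to the neighbouring C2 aryl group, giving the trans ketol; C2 keeps its spatial arrangement and only its descriptor changes from S to R. The oxaziridine should not epoxidise the prenyl alkene at −78 °C, and the short enolate lifetime and cold acidic quench are meant to prevent expulsion of the O1 aryloxide.

Step 9
Reactants: 14 (2R,3R)-2-[4-(tert-butyldimethylsilyloxy)-3-methoxyphenyl]-3-hydroxy-8-(3-methylbut-2-en-1-yl)-5,7-bis(triisopropylsilyloxy)-2,3-dihydro-4H-chromen-4-one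
Product: 15 (2R,3R)-3,5,7-trihydroxy-2-(4-hydroxy-3-methoxyphenyl)-8-(3-methylbut-2-en-1-yl)-2,3-dihydro-4H-chromen-4-one
Conditions: Bu4NF/AcOH (1:1, 3.5 equiv), degassed THF, 0 °C; pH 5–6 buffer work-up
Reagents that add atoms: none
Why: Fluoride-driven cleavage of three aryl silyl ethers. Acetic acid protonates the phenoxides as they form, so the base-sensitive trans ketol should be neither opened nor epimerised, and no acid strong enough to cyclise the prenyl group onto the C7 hydroxyl is present.

## Compound list

1 | 2,4,6-trihydroxyacetophenone | CC(=O)c1c(O)cc(O)cc1O | starting material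
2 | prenyl bromide (1-bromo-3-methylbut-2-ene) | CC(C)=CCBr | starting material
3 | 1-[2,4,6-trihydroxy-3-(3-methylbut-2-en-1-yl)phenyl]ethanone | CC(=O)c1c(O)cc(O)c(CC=C(C)C)c1O | intermediate
4 | 1-[2-hydroxy-3-(3-methylbut-2-en-1-yl)-4,6-bis(triisopropylsilyloxy)phenyl]ethanone | CC(=O)c1c(O[Si](C(C)C)(C(C)C)C(C)C)cc(O[Si](C(C)C)(C(C)C)C(C)C)c(CC=C(C)C)c1O | intermediate
5 | vanillin (4-hydroxy-3-methoxybenzaldehyde) | COc1cc(C=O)ccc1O | starting material
6 | 4-(tert-butyldimethylsilyloxy)-3-methoxybenzaldehyde | COc1cc(C=O)ccc1O[Si](C)(C)C(C)(C)C | intermediate
7 | [4-(tert-butyldimethylsilyloxy)-3-methoxyphenyl]methanol | COc1cc(CO)ccc1O[Si](C)(C)C(C)(C)C | intermediate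
8 | 1-[2-{[4-(tert-butyldimethylsilyloxy)-3-methoxybenzyl]oxy}-3-(3-methylbut-2-en-1-yl)-4,6-bis(triisopropylsilyloxy)phenyl]ethanone | CC(=O)c1c(O[Si](C(C)C)(C(C)C)C(C)C)cc(O[Si](C(C)C)(C(C)C)C(C)C)c(CC=C(C)C)c1OCc1ccc(O[Si](C)(C)C(C)(C)C)c(OC)c1 | intermediate
9 | lithium enolate of 8 (lithium 1-arylethen-1-olate, aryl as in 8) | [Li+].[O-]C(=C)c1c(O[Si](C(C)C)(C(C)C)C(C)C)cc(O[Si](C(C)C)(C(C)C)C(C)C)c(CC=C(C)C)c1OCc1ccc(O[Si](C)(C)C(C)(C)C)c(OC)c1 | intermediate
10 | 4,4,4-trifluoro-1-[2-{[4-(tert-butyldimethylsilyloxy)-3-methoxybenzyl]oxy}-3-(3-methylbut-2-en-1-yl)-4,6-bis(triisopropylsilyloxy)phenyl]butane-1,3-dione | O=C(CC(=O)C(F)(F)F)c1c(O[Si](C(C)C)(C(C)C)C(C)C)cc(O[Si](C(C)C)(C(C)C)C(C)C)c(CC=C(C)C)c1OCc1ccc(O[Si](C)(C)C(C)(C)C)c(OC)c1 | intermediate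
11 | 2-diazo-1-[2-{[4-(tert-butyldimethylsilyloxy)-3-methoxybenzyl]oxy}-3-(3-methylbut-2-en-1-yl)-4,6-bis(triisopropylsilyloxy)phenyl]ethanone | [N-]=[N+]=CC(=O)c1c(O[Si](C(C)C)(C(C)C)C(C)C)cc(O[Si](C(C)C)(C(C)C)C(C)C)c(CC=C(C)C)c1OCc1ccc(O[Si](C)(C)C(C)(C)C)c(OC)c1 | intermediate
12 | (2S)-2-[4-(tert-butyldimethylsilyloxy)-3-methoxyphenyl]-8-(3-methylbut-2-en-1-yl)-5,7-bis(triisopropylsilyloxy)-2,3-dihydro-4H-chromen-4-one | COc1cc([C@H]2Oc3c(CC=C(C)C)c(O[Si](C(C)C)(C(C)C)C(C)C)cc(O[Si](C(C)C)(C(C)C)C(C)C)c3C(=O)C2)ccc1O[Si](C)(C)C(C)(C)C | intermediate
13 | sodium enolate of 12 (sodium (2S)-2-aryl-2H-chromen-4-olate, substituents as in 12) | [Na+].COc1cc([C@H]2Oc3c(CC=C(C)C)c(O[Si](C(C)C)(C(C)C)C(C)C)cc(O[Si](C(C)C)(C(C)C)C(C)C)c3C([O-])=C2)ccc1O[Si](C)(C)C(C)(C)C | intermediate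
14 | (2R,3R)-2-[4-(tert-butyldimethylsilyloxy)-3-methoxyphenyl]-3-hydroxy-8-(3-methylbut-2-en-1-yl)-5,7-bis(triisopropylsilyloxy)-2,3-dihydro-4H-chromen-4-one | COc1cc([C@H]2Oc3c(CC=C(C)C)c(O[Si](C(C)C)(C(C)C)C(C)C)cc(O[Si](C(C)C)(C(C)C)C(C)C)c3C(=O)[C@@H]2O)ccc1O[Si](C)(C)C(C)(C)C | intermediate
15 | (2R,3R)-3,5,7-trihydroxy-2-(4-hydroxy-3-methoxyphenyl)-8-(3-methylbut-2-en-1-yl)-2,3-dihydro-4H-chromen-4-one | COc1cc([C@H]2Oc3c(CC=C(C)C)c(O)cc(O)c3C(=O)[C@@H]2O)ccc1O | target

## Step count and least certain steps

Total step count: 9. Longest linear sequence: 7 steps (steps 1, 2, 5, 6, 7, 8, 9 from 1; the branch of steps 3 and 4 from 5 joins at step 5 and is equally long).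

**Step 7, the insertion.** The most likely failure is diversion of the carbene to O1 (oxonium ylide formation) followed by 1,2-migration of the electron-rich benzyl group. Erosion of enantioselection is the second concern, because an acceptor-only carbene reacts through an early transition state and hydride transfer from so strongly donor-substituted a benzylic position may become stepwise. The fallback replaces carbene chemistry with conjugate arylation and sets out from 4. Condensation with Me2NCH(OMe)2 should give the enaminone F1, which should close under mild acid (pyridinium tosylate, toluene, warm) with loss of dimethylamine to the chromone F2. Asymmetric Hayashi–Miyaura-type 1,4-addition of the known arylboronic acid F3 under [Rh(OH)(cod)]2 with a chiral atropisomeric bisphosphine, a known entry to enantioenriched 2-arylchroman-4-ones from chromones, comes back to the route at 12. The ligand antipode is chosen for the (2S) product.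

**Step 8, the hydroxylation.** The most likely failure is β-elimination of the O1 aryloxide from the enolate, that is, opening of ring C; reclosure would erase the C2 configuration. Addition of the enolate to the sulfonylimine co-product is a lesser concern. The fallback avoids the anionic enolate and sets out from 12. Soft enolisation (Me3SiOTf, Et3N, CH2Cl2, 0 °C) should give the trimethylsilyl enol ether F4. Oxidation of F4 with the same 2-sulfonyloxaziridine under neutral conditions (CHCl3, rt to 50 °C, a Rubottom-type oxidation), again anti to the C2 aryl group, should give the 3-trimethylsilyloxy ketone F5 after silyl transfer. Aqueous citric acid in THF then removes the trimethylsilyl group and comes back to the route at 14.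

**Step 5, the etherification.** The most likely failure is slow or incomplete reaction because the phenol is chelated to the acetyl carbonyl and flanked on both sides, so that the activated benzylic alcohol is consumed by the reduced azodicarboxylate instead. The fallback sets out from 7. An Appel reaction (CBr4, PPh3, CH2Cl2, 0 °C) should give the benzylic bromide F6, which is used at once in a Williamson alkylation of 4 (K2CO3, acetone, rt, catalytic Bu4NI) and comes back to the route at 8. The triisopropylsilyl groups on ring A are what make this mild carbonate step tolerable.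

**Step 2, the selective silylation (and step 1 before it).** The most likely failure is incomplete discrimination between the two carbonyl-flanking hydroxyls, which would carry the prenyl group to C6 of the chromanone; step 1 may also suffer over-alkylation. The fallback fixes the regiochemistry by a sigmatropic shift and sets out from 1.
- Bis-silylation (iPr3SiCl, imidazole) should give the chelated phenol F7, the only possible isomer with one carbonyl-flanking hydroxyl free.
- O-alkylation with 3-chloro-3-methylbut-1-yne (DBU, catalytic CuCl2, MeCN, 0 °C) should give the 1,1-dimethylpropargyl ether F8.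
- Semi-hydrogenation (H2, Pd/CaCO3 poisoned with Pb(OAc)2, quinoline) should give the 1,1-dimethylallyl ether F9.
- Aromatic Claisen rearrangement (toluene, 110 °C) delivers a normal prenyl group to the only free ortho carbon and frees the hydroxyl beside it, which comes back to the route at 4.

## Further compounds

F1 | step 7 | (E)-3-(dimethylamino)-1-[2-hydroxy-3-(3-methylbut-2-en-1-yl)-4,6-bis(triisopropylsilyloxy)phenyl]prop-2-en-1-one | CN(C)/C=C/C(=O)c1c(O[Si](C(C)C)(C(C)C)C(C)C)cc(O[Si](C(C)C)(C(C)C)C(C)C)c(CC=C(C)C)c1O
F2 | step 7 | 8-(3-methylbut-2-en-1-yl)-5,7-bis(triisopropylsilyloxy)-4H-chromen-4-one | O=c1ccoc2c(CC=C(C)C)c(O[Si](C(C)C)(C(C)C)C(C)C)cc(O[Si](C(C)C)(C(C)C)C(C)C)c12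
F3 | step 7 | [4-(tert-butyldimethylsilyloxy)-3-methoxyphenyl]boronic acid | COc1cc(B(O)O)ccc1O[Si](C)(C)C(C)(C)C
F4 | step 8 | (2S)-2-[4-(tert-butyldimethylsilyloxy)-3-methoxyphenyl]-8-(3-methylbut-2-en-1-yl)-5,7-bis(triisopropylsilyloxy)-4-(trimethylsilyloxy)-2H-chromene | COc1cc([C@H]2Oc3c(CC=C(C)C)c(O[Si](C(C)C)(C(C)C)C(C)C)cc(O[Si](C(C)C)(C(C)C)C(C)C)c3C(O[Si](C)(C)C)=C2)ccc1O[Si](C)(C)C(C)(C)C
F5 | step 8 | (2R,3R)-2-[4-(tert-butyldimethylsilyloxy)-3-methoxyphenyl]-8-(3-methylbut-2-en-1-yl)-5,7-bis(triisopropylsilyloxy)-3-(trimethylsilyloxy)-2,3-dihydro-4H-chromen-4-one | COc1cc([C@H]2Oc3c(CC=C(C)C)c(O[Si](C(C)C)(C(C)C)C(C)C)cc(O[Si](C(C)C)(C(C)C)C(C)C)c3C(=O)[C@@H]2O[Si](C)(C)C)ccc1O[Si](C)(C)C(C)(C)C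
F6 | step 5 | [4-(bromomethyl)-2-methoxyphenoxy](tert-butyl)dimethylsilane | COc1cc(CBr)ccc1O[Si](C)(C)C(C)(C)C
F7 | step 2 | 1-[2-hydroxy-4,6-bis(triisopropylsilyloxy)phenyl]ethanone | CC(=O)c1c(O)cc(O[Si](C(C)C)(C(C)C)C(C)C)cc1O[Si](C(C)C)(C(C)C)C(C)C
F8 | step 2 | 1-[2-(2-methylbut-3-yn-2-yloxy)-4,6-bis(triisopropylsilyloxy)phenyl]ethanone | CC(=O)c1c(OC(C)(C)C#C)cc(O[Si](C(C)C)(C(C)C)C(C)C)cc1O[Si](C(C)C)(C(C)C)C(C)C
F9 | step 2 | 1-[2-(2-methylbut-3-en-2-yloxy)-4,6-bis(triisopropylsilyloxy)phenyl]ethanone | CC(=O)c1c(OC(C)(C)C=C)cc(O[Si](C(C)C)(C(C)C)C(C)C)cc1O[Si](C(C)C)(C(C)C)C(C)C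
A1 | alternative 1 | (2R,3R)-3-(tert-butyldimethylsilyloxy)-5,7-dihydroxy-2-[3-methoxy-4-(methoxymethoxy)phenyl]-8-(3-methylbut-2-en-1-yl)-2,3-dihydro-4H-chromen-4-one | COc1cc([C@H]2Oc3c(CC=C(C)C)c(O)cc(O)c3C(=O)[C@@H]2O[Si](C)(C)C(C)(C)C)ccc1OCOC
A2 | alternative 1 | (2R,3R)-5-bromo-3-(tert-butyldimethylsilyloxy)-2-[3-methoxy-4-(methoxymethoxy)phenyl]-2,3-dihydro-4H-pyran-4-one | COCOc1ccc(cc1OC)[C@H]1OC=C(Br)C(=O)[C@@H]1O[Si](C)(C)C(C)(C)C
A3 | alternative 1 | 1-methoxy-7-methyl-1,3-bis(trimethylsilyloxy)octa-1,3,6-triene | COC(O[Si](C)(C)C)=CC(O[Si](C)(C)C)=CCC=C(C)C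
A4 | alternative 2 | (2R,3R)-3-hydroxy-2-[3-methoxy-4-(methoxymethoxy)phenyl]-5,7-bis(methoxymethoxy)-8-(3-methylbut-2-en-1-yl)-2,3-dihydro-4H-chromen-4-one | COc1cc([C@H]2Oc3c(CC=C(C)C)c(OCOC)cc(OCOC)c3C(=O)[C@@H]2O)ccc1OCOC
A5 | alternative 2 | 2-{1-[3-methoxy-4-(methoxymethoxy)phenyl]-2-oxoethoxy}-4,6-bis(methoxymethoxy)-3-(3-methylbut-2-en-1-yl)benzaldehyde (configurationally labile at the α-carbon) | COCOc1ccc(cc1OC)C(C=O)Oc1c(CC=C(C)C)c(OCOC)cc(OCOC)c1C=O
A6 | alternative 3 | 2,3-trans-2-[4-(tert-butyldimethylsilyloxy)-3-methoxyphenyl]-5,7-bis(tert-butyldimethylsilyloxy)-4-methoxy-8-(3-methylbut-2-en-1-yl)-3-(4,4,5,5-tetramethyl-1,3,2-dioxaborolan-2-yl)chromane, C2 and C3 arranged as in 15 | COc1cc([C@H]2Oc3c(CC=C(C)C)c(O[Si](C)(C)C(C)(C)C)cc(O[Si](C)(C)C(C)(C)C)c3C(OC)[C@@H]2B4OC(C)(C)C(C)(C)O4)ccc1O[Si](C)(C)C(C)(C)C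
A7 | alternative 3 | 3,5-bis(tert-butyldimethylsilyloxy)-2-(dimethoxymethyl)-6-(3-methylbut-2-en-1-yl)phenol | COC(OC)c1c(O[Si](C)(C)C(C)(C)C)cc(O[Si](C)(C)C(C)(C)C)c(CC=C(C)C)c1O
A8 | alternative 3 | (E)-2-{2-[4-(tert-butyldimethylsilyloxy)-3-methoxyphenyl]ethenyl}-4,4,5,5-tetramethyl-1,3,2-dioxaborolane | COc1cc(/C=C/B2OC(C)(C)C(C)(C)O2)ccc1O[Si](C)(C)C(C)(C)C
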